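**Strategy.** Everything rests on opening ring B, the hexasubstituted ring that carries the C-methyl, into a cyclobutenone and an ynol ether. One thermal cascade (4π opening, ketene–alkyne [2+2], 4π opening, 6π closure) then builds ring B on the bridging CH2 in a single operation. It exploits the alternating oxygens of ring B: the hydroxyl carbon between the CH2 carbon and the methyl carbon comes from the ketene C=O, the methoxyl carbon beside the bridge from the alkynyl ether, and the second hydroxyl carbon from a benzyl vinylogous ester. The precursors are racemic 3-(benzyloxy)-4-methylcyclobutenone and a 1-methoxyalkyne bearing MOM-protected ring A on its propargylic CH2; both acetyl groups are added last.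

Key step: step 7

Remark: the target has no stereocentre; the sp3 ring carbons of 4, 5, 16 and 18 are racemic and are erased when ring B aromatizes, so no stereocontrol is needed (MOM = methoxymethyl).

**Route**

Step 1
Reactants: 1 propionyl chloride; 2 ethoxyacetylene
Product: 4 racemic 3-ethoxy-4-methylcyclobut-2-en-1-one, via methylketene 3 (not isolated)
Conditions: Et3N, Et2O, 0 °C → rt (1 added slowly to 2 in excess and Et3N)
Reagents that add atoms: none
Why: Dehydrochlorination gives methylketene 3, and its ketene–ynol ether [2+2] cycloaddition joins the ketene carbonyl carbon to the unsubstituted, nucleophilic alkyne carbon, which places the methyl on the sp3 ring carbon next to the ethoxy-bearing carbon; that stereocentre forms racemic and is destroyed in step 7.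

Step 2
Reactants: 4 racemic 3-ethoxy-4-methylcyclobut-2-en-1-one
Product: 5 racemic 3-(benzyloxy)-4-methylcyclobut-2-en-1-one
Conditions: BnOH (3 equiv), PPTS (cat.), toluene, 50 °C, 5 Å molecular sieves (ethanol trap)
Reagents that add atoms: benzyl alcohol, OCc1ccccc1
Why: Acid-catalysed transetherification of a vinylogous ester (benzyl alcohol adds to the O-protonated enone at the alkoxy carbon, then ethanol is lost) should exchange the ether without moving the ring double bond, because the mild acid and removal of ethanol keep the enol intermediate from ketonising; benzyl is chosen so that this oxygen can later be freed by hydrogenolysis beside two methyl ethers.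

Step 3
Reactants: 6 5-methoxyresorcinol
Product: 7 1-methoxy-3,5-bis(methoxymethoxy)benzene
Conditions: MOMCl, iPr2NEt, CH2Cl2, 0 °C → rt
Reagents that add atoms: chloromethyl methyl ether, COCCl
Why: Double O-alkylation of the phenols under amine base (Williamson-type acetal formation) gives the bis-MOM ether, whose acetal oxygens direct the lithiation of step 4 and tolerate base, organolithium reagents and heat.

Step 4
Reactants: 7 1-methoxy-3,5-bis(methoxymethoxy)benzene
Product: 9 [4-methoxy-2,6-bis(methoxymethoxy)phenyl]methanol, via aryllithium 8 (not isolated)
Conditions: n-BuLi, THF, 0 °C → rt; (CH2O)n, 0 °C → rt; H2O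
Reagents that add atoms: paraformaldehyde (reacts as formaldehyde), C=O
Why: Directed ortho-metalation should occur at the one ring carbon flanked by both MOM ethers, which are stronger chelating directors than the methyl ether, and the aryllithium adds to formaldehyde released from paraformaldehyde to give the benzylic alcohol in one operation.

Step 5
Reactants: 9 [4-methoxy-2,6-bis(methoxymethoxy)phenyl]methanol
Product: 11 2-(chloromethyl)-5-methoxy-1,3-bis(methoxymethoxy)benzene, via benzylic mesylate 10 (not isolated)
Conditions: MsCl, iPr2NEt, CH2Cl2, −20 °C → rt; cold aq NaHCO3 wash; used crude at once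
Reagents that add atoms: methanesulfonyl chloride, CS(=O)(=O)Cl
Why: Sulfonylation gives a mesylate that the electron-rich ring ionises readily, so the ammonium chloride formed in the same flask converts it to the benzylic chloride (sulfonate-to-halide substitution) under buffered, acid-free conditions that leave the MOM acetals intact; the chloride is preferred to the bromide because it is less prone to ionise on handling.

Step 6
Reactants: 12 chloroacetaldehyde dimethyl acetal; 11 2-(chloromethyl)-5-methoxy-1,3-bis(methoxymethoxy)benzene
Product: 14 5-methoxy-1,3-bis(methoxymethoxy)-2-(3-methoxyprop-2-yn-1-yl)benzene, via lithium methoxyacetylide 13 (not isolated)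
Conditions: 12, LiNEt2 (3 equiv per 12, stock solution), THF, 0 °C; then 11, DMPU, −78 °C → rt; product purified on Et3N-deactivated silica
Reagents that add atoms: none
Why: Three equivalents of lithium amide convert the chloroacetal by double elimination (loss of methanol, then of HCl) and deprotonation into lithium methoxyacetylide, a strong, unhindered carbon nucleophile that displaces the benzylic chloride in an SN2 alkylation accelerated by DMPU; the methyl ynol ether is chosen because it cannot fragment by a retro-ene path on later heating.

Step 7
Reactants: 5 racemic 3-(benzyloxy)-4-methylcyclobut-2-en-1-one; 14 5-methoxy-1,3-bis(methoxymethoxy)-2-(3-methoxyprop-2-yn-1-yl)benzene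
Product: 19 5-(benzyloxy)-3-methoxy-2-{[4-methoxy-2,6-bis(methoxymethoxy)phenyl]methyl}-6-methylphenol, via vinylketene 15 (not isolated), via vinylcyclobutenone 16 (not isolated), via dienylketene 17 (not isolated), via cyclohexadienone 18 (not isolated)
Conditions: toluene, 80 °C, then 120 °C (sealed tube, Ar); then K2CO3, MeOH, rt
Reagents that add atoms: none
Why: Heating opens 5 by a conrotatory 4π-electrocyclic reaction (methyl turning outward) to vinylketene 15, whose C=C adds [2+2] to ynol ether 14, the ketene carbonyl carbon bonding to the alkyne carbon that bears the ring A CH2 and the ketene α-carbon to the methoxy-bearing carbon; vinylcyclobutenone 16 then opens (4π) to dienylketene 17. The closest known reaction type is the Danheiser benzannulation of cyclobutenones with alkoxy- or siloxyalkynes. Ring B closes by a thermal disrotatory 6π-electrocyclization of 17, which re-forms the bond between the former acyl carbon and the methyl-bearing carbon of 5, and cyclohexadienone 18 tautomerizes irreversibly to phenol 19. No stereocentre is set: the racemic sp3 carbons of 5, 16 and 18 all become aromatic carbons. The only selectivity needed is the regiochemistry of the [2+2] event, and the polarization of the ynol ether (nucleophilic at the carbon remote from oxygen) towards the electrophilic ketene carbon secures it, which places the CH2-bearing carbon between the new C–OH and the C–OMe. Opening of 16 to the non-cyclizable dienylketene isomer is reversible, so the hold at 120 °C should drain it through 17, the methyl ynol ether has no retro-ene path, the neutral medium spares the MOM and benzyl ethers, and the carbonate–methanol treatment returns any 19 that was O-acylated by 15.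

Step 8
Reactants: 19 5-(benzyloxy)-3-methoxy-2-{[4-methoxy-2,6-bis(methoxymethoxy)phenyl]methyl}-6-methylphenol
Product: 21 4-[(2,6-dihydroxy-4-methoxyphenyl)methyl]-5-methoxy-2-methylbenzene-1,3-diol, via MOM-protected diol 20 (not isolated)
Conditions: H2 (1 atm), Pd/C, EtOAc–MeOH, rt; filter; then conc. HCl (cat.), MeOH, 45 °C, Ar
Reagents that add atoms: none
Why: Hydrogenolysis over palladium on carbon cleaves only the benzyl aryl ether, and methanolic HCl then transfers both MOM groups to the solvent as dimethoxymethane (acetal exchange), so all three masked phenols are freed in one telescoped operation without touching the two methyl ethers or the diarylmethane.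

Step 9
Reactants: 21 4-[(2,6-dihydroxy-4-methoxyphenyl)methyl]-5-methoxy-2-methylbenzene-1,3-diol
Product: 23 1-{3-[(3-acetyl-2,6-dihydroxy-4-methoxyphenyl)methyl]-4,6-dihydroxy-2-methoxy-5-methylphenyl}ethan-1-one (target), via bis(ketiminium) dichloride 22 (not isolated)
Conditions: MeCN, ZnCl2, HCl (g), Et2O, 0 °C → rt; then H2O, 90 °C
Reagents that add atoms: acetonitrile, CC#N; water, O
Why: In a twofold Hoesch acylation each phloroglucinol-type ring attacks the activated nitrile once, ring B at its only free carbon and ring A at either of its two equivalent free carbons (each ortho to a hydroxyl and to the methoxyl and para to a hydroxyl), the ketiminium group deactivates its ring against a second acylation, and aqueous hydrolysis gives the two aryl methyl ketones.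

**Compound list**

1 | propionyl chloride | CCC(Cl)=O | starting material
2 | ethoxyacetylene | CCOC#C | starting material
3 | methylketene | CC=C=O | intermediate (not isolated)
4 | 3-ethoxy-4-methylcyclobut-2-en-1-one (racemic) | CCOC1=CC(=O)C1C | intermediate
5 | 3-(benzyloxy)-4-methylcyclobut-2-en-1-one (racemic) | CC1C(=O)C=C1OCc1ccccc1 | intermediate
6 | 5-methoxyresorcinol | COc1cc(O)cc(O)c1 | starting material
7 | 1-methoxy-3,5-bis(methoxymethoxy)benzene | COCOc1cc(OC)cc(OCOC)c1 | intermediate
8 | [4-methoxy-2,6-bis(methoxymethoxy)phenyl]lithium | [Li]c1c(OCOC)cc(OC)cc1OCOC | intermediate (not isolated)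
9 | [4-methoxy-2,6-bis(methoxymethoxy)phenyl]methanol | OCc1c(OCOC)cc(OC)cc1OCOC | intermediate
10 | [4-methoxy-2,6-bis(methoxymethoxy)phenyl]methyl methanesulfonate | CS(=O)(=O)OCc1c(OCOC)cc(OC)cc1OCOC | intermediate (not isolated)
11 | 2-(chloromethyl)-5-methoxy-1,3-bis(methoxymethoxy)benzene | ClCc1c(OCOC)cc(OC)cc1OCOC | intermediate
12 | chloroacetaldehyde dimethyl acetal (2-chloro-1,1-dimethoxyethane) | COC(CCl)OC | starting material
13 | lithium methoxyacetylide | [Li]C#COC | intermediate (not isolated)
14 | 5-methoxy-1,3-bis(methoxymethoxy)-2-(3-methoxyprop-2-yn-1-yl)benzene | COC#CCc1c(OCOC)cc(OC)cc1OCOC | intermediate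
15 | (3Z)-3-(benzyloxy)penta-1,3-dien-1-one | C/C=C(\OCc1ccccc1)C=C=O | intermediate (not isolated)
16 | 4-[(1Z)-1-(benzyloxy)prop-1-en-1-yl]-3-methoxy-2-{[4-methoxy-2,6-bis(methoxymethoxy)phenyl]methyl}cyclobut-2-en-1-one (racemic) | C/C=C(\OCc1ccccc1)C1C(=O)C(Cc2c(OCOC)cc(OC)cc2OCOC)=C1OC | intermediate (not isolated)
17 | (3E,5Z)-5-(benzyloxy)-3-methoxy-2-{[4-methoxy-2,6-bis(methoxymethoxy)phenyl]methyl}hepta-1,3,5-trien-1-one | O=C=C(Cc1c(OCOC)cc(OC)cc1OCOC)/C(OC)=C\C(OCc1ccccc1)=C\C | intermediate (not isolated)
18 | 5-(benzyloxy)-3-methoxy-2-{[4-methoxy-2,6-bis(methoxymethoxy)phenyl]methyl}-6-methylcyclohexa-2,4-dien-1-one (racemic) | CC1C(=O)C(Cc2c(OCOC)cc(OC)cc2OCOC)=C(OC)C=C1OCc1ccccc1 | intermediate (not isolated)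
19 | 5-(benzyloxy)-3-methoxy-2-{[4-methoxy-2,6-bis(methoxymethoxy)phenyl]methyl}-6-methylphenol | COc1cc(OCc2ccccc2)c(C)c(O)c1Cc1c(OCOC)cc(OC)cc1OCOC | intermediate
20 | 5-methoxy-4-{[4-methoxy-2,6-bis(methoxymethoxy)phenyl]methyl}-2-methylbenzene-1,3-diol | COc1cc(O)c(C)c(O)c1Cc1c(OCOC)cc(OC)cc1OCOC | intermediate (not isolated)
21 | 4-[(2,6-dihydroxy-4-methoxyphenyl)methyl]-5-methoxy-2-methylbenzene-1,3-diol | COc1cc(O)c(C)c(O)c1Cc1c(O)cc(OC)cc1O | intermediate
22 | bis(ketiminium) dichloride of the target (both C=O replaced by C=NH2+, two chloride counter-ions) | COc1cc(O)c(Cc2c(O)c(C)c(O)c(C(C)=[NH2+])c2OC)c(O)c1C(C)=[NH2+].[Cl-].[Cl-] | intermediate (not isolated)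
23 | 1-{3-[(3-acetyl-2,6-dihydroxy-4-methoxyphenyl)methyl]-4,6-dihydroxy-2-methoxy-5-methylphenyl}ethan-1-one | COc1cc(O)c(Cc2c(O)c(C)c(O)c(C(C)=O)c2OC)c(O)c1C(C)=O | target

**Step count**

Total: 9 steps. Longest linear sequence: 7 steps (6 → 7 → 9 → 11 → 14 → 19 → 21 → 23, steps 3 to 9); the cyclobutenone branch (steps 1 and 2) joins at step 7.

**Steps most likely to fail**

1. Step 7 (benzannulation). The vinylogous-ester cyclobutenone may open too slowly, so that the ynol ether is lost to decomposition before the vinylketene captures it. The cascade may also stall at the vinylcyclobutenone stage, or the vinylketene may dimerise. The fallback gives up the cycloaddition and forms the diarylmethane bond by Friedel–Crafts chemistry; it sets out from 7 and 9 and comes back at 20. Compound 7 is lithiated as in step 4 and the aryllithium 8 is quenched with MeI to give 5-methoxy-1,3-bis(methoxymethoxy)-2-methylbenzene F1. HCl in methanol then frees 5-methoxy-2-methylbenzene-1,3-diol F2, a symmetrical ring B nucleophile whose two free ring carbons are equivalent. Benzylation of an excess of F2 with alcohol 9 under a catalytic Lewis acid (Sc(OTf)3, MeCN, 0 °C) should give 20, and the route continues with the acid stage of step 8. Any MOM loss during the coupling is harmless there.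

2. Step 2 (alkoxy exchange). Ketonisation of the mixed-ketal enol followed by elimination towards the methyl-bearing carbon would move the ring double bond and deliver the methyl to the wrong ring B carbon in step 7. Adventitious water would hydrolyse the enol ether. The fallback avoids the exchange; it sets out from 1 and comes back at 5. Benzyl alcohol is added to trichloroethylene (KH, THF) to give benzyl (E)-1,2-dichlorovinyl ether F3. Two equivalents of n-BuLi at −78 °C convert it by elimination and chlorine–lithium exchange into lithium benzyloxyacetylide F4, and a methanol quench gives benzyloxyacetylene F5. This is used cold and at once in the [2+2] cycloaddition with methylketene 3, generated from 1 and Et3N as in step 1, to form 5 directly.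

3. Step 6 (alkylation). The benzylic chloride may ionise, with participation of an ortho acetal oxygen or self-alkylation, faster than it is displaced. Residual base may also cause propargyl-to-allenyl isomerisation of the product. The fallback replaces the displacement by a cross-coupling; it sets out from 13 (generated from 12 as in step 6) and 11 and comes back at 14. The acetylide 13 is quenched with Bu3SnCl to give tributyl(methoxyethynyl)stannane F6. Stille coupling of F6 with chloride 11 (Pd(PPh3)4, THF, 60 °C) proceeds by oxidative addition of the benzylic chloride to zerovalent palladium, alkynyl transmetalation and reductive elimination, and should deliver 14 under neutral conditions.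

**Further compounds**

F1 | step 7 | 5-methoxy-1,3-bis(methoxymethoxy)-2-methylbenzene | Cc1c(OCOC)cc(OC)cc1OCOC
F2 | step 7 | 5-methoxy-2-methylbenzene-1,3-diol | COc1cc(O)c(C)c(O)c1
F3 | step 2 | benzyl (E)-1,2-dichlorovinyl ether | Cl/C=C(/Cl)OCc1ccccc1
F4 | step 2 | lithium benzyloxyacetylide | [Li]C#COCc1ccccc1
F5 | step 2 | benzyloxyacetylene | C#COCc1ccccc1
F6 | step 6 | tributyl(methoxyethynyl)stannane | CCCC[Sn](CCCC)(CCCC)C#COC
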